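How high does target stand in the flask within 1.5 h, and when?

| flask | substrate | enzyme | remark | time |
|---|---|---|---|---|
| epsilon | 0.10 M | 5 µM | run made earlier |  |
| zeta | 0.10 M | 7.5 µM | run made earlier |  |
| beta | 0.20 M | 10 µM | run made earlier |  |
| flask | 0.10 M | 10 µM |  | 1.5 h |

| run | time / min | target / % | substrate / % |
|---|---|---|---|
| epsilon | 8.00 | 13 | 87 |
| epsilon | 12.0 | 17 | 76 |
| epsilon | 20.0 | 21 | 67 |
| epsilon | 30.0 | 34 | 62 |
| epsilon | 40.0 | 34 | 55 |
| epsilon | 60.0 | 35 | 47 |
| epsilon | 90.0 | 32 | 40 |
| zeta | 8.00 | 13 | 80 |
| zeta | 12.0 | 26 | 69 |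
| zeta | 20.0 | 32 | 60 |
| zeta | 30.0 | 37 | 55 |
| zeta | 40.0 | 39 | 44 |
| zeta | 60.0 | 36 | 35 |
| zeta | 90.0 | 36 | 33 |
| beta | 8.00 | 18 | 83 |
| beta | 15.0 | 25 | 73 |
| beta | 30.0 | 45 | 48 |
| beta | 50.0 | 52 | 35 |
| beta | 90.0 | 56 | 27 |

(readings scatter by 2 percentage points)

- time up to 1.5 h at which target stands highest
- the amount of target, in percent of the substrate charged, at that time

- a reading or a percentage of target counts all its forms, free or not

Two views compete. The first takes enzyme × time as the clock: “The runs collapse fairly well on enzyme × time”. On that view the flask is zeta run faster. This is the forecast: 39% (range 35% to 44%) at 0.6 h (range 0.35 h to 1.1 h).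

The second view is my own. Enzyme makes target, but target may be lost on plain time, as a first-order loss. Zeta's highest target reading, 39% at 40.0 min, stands beside substrate 44%. So 17.0% of the charge is missing. Integrating d(missing)/dt = k·c(target) gives missing = k × mean target × time. I take the reading at half that time, 32%, as the mean. As a reading, that gives 0.0133 min⁻¹, the holding loss: the share of held target lost per minute.

The flask reaches zeta's enzyme-time in 30.0 min. I assume substrate and mean target then match zeta's, while the shorter time brings the missing share down to an estimated 12.8%. My reckoning therefore gives 43.2% at 30.0 min, higher and earlier than the forecast.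

The flask gives 44.5% at 0.587 h. The forecast's time holds, but the height lies above its range. Enzyme × time still fits at one early point: at 0.150 h the flask holds target 26.4%, and zeta read 26% at 12.0 min, the same enzyme-time. In this flask, the holding loss over 0.587 h, with target at half that time, 38.8%, taken as the mean, gives 18.2%, against 16.0% of isomer of the product.

    enzyme + target → spent catalyst (k = 0.570 L mol⁻¹ min⁻¹)
    target ⇌ isomer of the product (K = 1.40, k = 0.0160 min⁻¹)
    substrate + enzyme → target + enzyme, rate k3*[substrate]^2.5*[enzyme]/(1 + ([substrate]/Kh3)^2.5) (0.0720 M, k = 3.90 × 10⁵ L²·⁵ mol⁻²·⁵ min⁻¹)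
    crystals ⇌ target, rate k4*(cs4 - [target]) while solid is left; crystals form when [target] > cs4 (solubility = 43.0 mM, k = 0.340 min⁻¹)

The neighbour flask, like this one but with 0.25 M substrate, ends with target 52.4%, of which 35.1% is crystals. Taking its dissolved 17.3% at the end as the mean, the holding loss gives 20.7% by 1.50 h. The computed isomer of the product there is 15.9%.

(The numbers in the tables stem from a simulated flask for substances that don't exist, noise included.)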